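Assumption: the target carries no axial descriptor at its two biaryl bonds, so these are treated as stereochemically undefined (rotamers, not isomers to be controlled).

Consistency of the key-step structures: 13 and 19 map atom for atom onto 25. The change from 2S in 19 to 2R in 25 is a change of CIP priorities when C3 gains oxygen, not an inversion. The precursor design is refined only in the masking of the three oxygens that become O1 (an acid-labile acetal there, benzyl everywhere else).

Remark on stoichiometry: steps 8 and 12 are threefold. The numbered reactant that enters three times stands once under Reactants with its equivalents, and its second and third equivalents are entered again under the reagents that add atoms, so that every heavy atom of the product has a stated source.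

## Structural features

The target is a trimer of 3',4'-dihydroxyflavan-3-ol units: a central 5,7-dihydroxy unit whose ring A is bonded through C6 and C8 to C5 of two identical 7,8-dihydroxy units, so the three rings A form a meta-terphenyl with two tri-ortho-substituted biaryl bonds. Each ring C holds two adjacent stereocentres, C2 (carrying the catechol ring B) and C3 (carrying the hydroxyl), in the 2,3-trans (2R,3S) arrangement. The three pairs have the same configuration and are separated by aromatic rings, so no unit can relay stereochemistry to another. The twelve phenolic hydroxyls sit in catechol, pyrogallol-type and phloroglucinol-type arrays that oxidise easily in air and base, and C2 is a benzylic aryl-ether carbon that can epimerise through opening of ring C. The free polyphenol must therefore appear only in the last step, under neutral conditions. The real difficulty is doing everything three times on a crowded terphenyl: the biaryl bonds end at C5 of the outer units, a position electrophilic substitution does not reach, and six stereocentres must be set without a diastereomer mixture. The key step exploits the fact that each ring B is attached at C2, which at the chromone oxidation level (C4=O, C2=C3) is the β-carbon of an enone in a flat ring system without stereocentres. A chiral catalyst can then form the three C2–C1' bonds and the three C2 stereocentres together, and the C4 carbonyl afterwards lets C3 be oxygenated under the control of C2.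

## Logic of the disconnections

25 ⇒ 24. The twelve phenolic O–H groups are traced back to O–benzyl ethers. One neutral hydrogenolysis then frees all phenols at the end and the sensitive polyphenol is never carried through a reaction. The forward step must cleave twelve O–CH2Ph bonds while leaving the three cyclic benzylic C2–O1 bonds intact.

24 ⇒ 23 ⇒ 22. The three C4–H bonds are traced back to C4–OH and then to C4=O. The ketone is the group that both the C3 oxygenation and the key step require. The forward steps must deliver hydride to C4, ionise only the benzylic C4–O bond and leave C2 and C3 alone.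

22 ⇒ 20 ⇒ 19. The three C3–O bonds are cut. C3 is α to the C4 ketone, so the enol derivative 20 can be oxidised on the face away from the C2 aryl group, and the trans isomer is also the thermodynamic one. Three stereocentres disappear. The demand is that 20 be made without a free enolate, which could expel O1 and erase C2.

19 ⇒ 13 + 3 × 18 (key disconnection). The three C2–C1' bonds are cut. All remaining stereocentres vanish, three identical aryl groups come off as one reagent, and the precursor is a flat tris-enone. The forward step must add aryl to C2 of three electronically different enones with the same facial sense and go to completion at all three.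

18 ⇒ 15 ⇒ 14. The C–B bond is traced back to C–Br and the two O–benzyl bonds to the free hydroxyls of 14. Halogen–metal exchange must outrun benzylic deprotonation.

13 ⇒ 11 ⇒ 9 + 3 × 10. In each pyranone the O1–C2 bond and the C2–C3 bond are cut; C2 comes from 10 and C3 from an acetyl methyl group. This reduces three heterocycles to three methyl ketones. The oxygen that becomes O1 must be free at ring closure and masked before it, so it alone carries an acetal that the cyclisation acid removes.

9 ⇒ 8 + 2 × 4. The two biaryl bonds are cut. The central ring is the dielectrophile because its two coupling positions are the natural sites of electrophilic halogenation of a phloroglucinol ring. The outer ring is the boron partner. The forward step must form two tri-ortho-substituted biaryl bonds on one ring.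

4 ⇒ 3 ⇒ 2 ⇒ 1. The C–B bond lies ortho to the acetyl group, where electrophilic substitution does not go (it would go para to the C2 oxygen), so it is traced back to a C–H bond activated by the ketone itself. The two non-chelated hydroxyls carry benzyl groups and the chelated one the acetal. The forward steps rely on the hydrogen bond of the C2 hydroxyl for selective benzylation and on the carbonyl oxygen as directing group.

8 ⇒ 7 ⇒ 6 ⇒ 5. The two C–I bonds are cut at the only free ring positions, both activated by three oxygen donors. The acetal goes on after iodination because the iodination medium is acidic. Selective dibenzylation again relies on the chelated hydroxyl.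

## Other disconnections considered

Alternative 1: The cut runs through both outer rings A (C7–C8 and C8a–C4a). The forward step heats a bis(cyclobutenone) A2, built on an intact central flavan unit, with di-tert-butoxyethyne A3. Each four-membered ring opens to a vinylketene, adds the alkyne, reopens and closes by 6π electrocyclisation to the phenol, giving the 6,8-diarylflavan A1. In its favour, the pericyclic cascade needs no catalyst and fixes the substitution pattern of the outer rings by construction. The hindered biaryl bonds also exist before the outer rings do, so no tri-ortho-substituted cross-coupling is needed; on this point it is better than step 7 of the chosen plan. Against it, A3 is thermally sensitive (loss of isobutene), and A2 needs two cyclobutenones and two pre-formed diol side chains on a flavan core. A1 is also still far from the target: both outer rings C remain open and must be closed at C2–O1 with inversion after selective removal of tert-butyl ethers, in the presence of three kinds of protecting group. Structurally it treats the central unit differently from the outer ones, so the threefold symmetry is not used. Mechanistically its stereocentres come from earlier, separate asymmetric steps rather than from the key step. In step economy it is clearly longer before and after the key step than the chosen plan.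

Alternative 2: The cut is the C2–C3 bond of each ring C. A terphenyl tris(arylacetaldehyde) A5 reacts with three equivalents of the ylide from a chiral benzylsulfonium salt A6 (KOH) to give the tris-trans-epoxide A4. Each phenol, once unmasked, opens its epoxide at the benzylic carbon (6-endo, inversion) to the trans-flavan-3-ol. In its favour, C2 and C3 are set together and the product is already at the final oxidation level, so no C4 oxygen has to be removed. The endgame is therefore about three steps against five, which is better than the chosen plan. Like the chosen plan it uses three independent reagent-controlled events on an achiral precursor, where it is equal. Against it, A5 carries three enolisable, oxidation-prone arylacetaldehydes that must survive hydroxide. Sulfur-ylide epoxidation is generally less trans- and face-selective with aliphatic aldehydes than with aromatic ones, and six stereocentres depend on it. The chiral reagent is stoichiometric three times over. The later ring closure must be 6-endo rather than 5-exo at all three sites. A5 is also less robust than 13 and its three two-carbon side chains cost at least as many steps as the three pyranone closures.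

Alternative 3: The cut is the C3=C4 bond of each ring C. A tris-diene A8 (vinyl on C4a, 1-arylallyl ether on O1) is closed with the second-generation Grubbs catalyst (H2IMes)(PCy3)Cl2Ru=CHPh to the tris(flav-3-ene) A7, with loss of ethylene. In its favour, the metathesis is neutral and tolerant, which makes it equal in reliability to the pyranone closure of the chosen plan. A7 also needs only hydroboration–oxidation (anti to the C2 aryl) and hydrogenolysis to reach the target, two steps against five, which is better. Against it, the key step makes rings but no stereocentre: the three C2 centres must already be present in A8. That means an enantioselective O-allylation of three di-ortho-substituted phenols with a 1-arylallyl electrophile, which has less precedent than the conjugate arylation of chromones. The allylic and benzylic C–O bonds of A8 are prone to ionisation and sigmatropic rearrangement, and A7 can racemise through reversible electrocyclic opening of the chromene ring. Overall the step count is similar or slightly lower, but the hard asymmetric event moves to a place with weaker control, whereas the chosen plan sets C2 on a rigid, robust, stereocentre-free precursor.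

Key step: step 12

## Route

Step 1
Reactants: 1 1-(2,3,4-trihydroxyphenyl)ethanone
Product: 2 1-[3,4-bis(benzyloxy)-2-hydroxyphenyl]ethanone
Conditions: BnBr (2.1 equiv), K2CO3, DMF, 25 °C
Reagents that add atoms: benzyl bromide, BrCc1ccccc1
Why: Williamson etherification; the C2 hydroxyl is held in a hydrogen bond to the acetyl oxygen and is the least nucleophilic, so two equivalents of halide with a weak base should alkylate only O3 and O4.

Step 2
Reactants: 2 1-[3,4-bis(benzyloxy)-2-hydroxyphenyl]ethanone
Product: 3 1-[3,4-bis(benzyloxy)-2-(methoxymethoxy)phenyl]ethanone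
Conditions: NaH, DMF, 0 °C; MeOCH2Cl, 0 → 25 °C
Reagents that add atoms: chloromethyl methyl ether, COCCl
Why: Full deprotonation breaks the chelate and the phenoxide is alkylated (acetal protection); this acetal survives borylation, cross-coupling and the amide acetal and leaves under the acid that later closes the pyranone.

Step 3
Reactants: 3 1-[3,4-bis(benzyloxy)-2-(methoxymethoxy)phenyl]ethanone
Product: 4 1-[3,4-bis(benzyloxy)-2-(methoxymethoxy)-6-(4,4,5,5-tetramethyl-1,3,2-dioxaborolan-2-yl)phenyl]ethanone
Conditions: [Ir(OMe)(cod)]2 (2 mol %), AsPh3 (8 mol %), B2pin2 (1.2 equiv), octane, 120 °C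
Reagents that add atoms: bis(pinacolato)diboron, CC1(C)OB(OC1(C)C)B1OC(C)(C)C(C)(C)O1
Why: Ketone-directed C–H borylation with monovalent iridium: the carbonyl oxygen binds the iridium boryl species formed with the weakly donating AsPh3 and delivers it to the only ortho C–H bond (C6), the other ortho position carrying the acetal; without a directing group the benzyl rings should react slowly with this ligand.

Step 4
Reactants: 5 1-(2,4,6-trihydroxyphenyl)ethanone
Product: 6 1-[2,4-bis(benzyloxy)-6-hydroxyphenyl]ethanone
Conditions: BnBr (2.0 equiv), K2CO3, DMF, 25 °C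
Reagents that add atoms: benzyl bromide, BrCc1ccccc1
Why: Williamson etherification; after the para and one ortho oxygen are benzylated the last ortho hydroxyl is chelated to the acetyl group and should resist alkylation under these mild conditions.

Step 5
Reactants: 6 1-[2,4-bis(benzyloxy)-6-hydroxyphenyl]ethanone
Product: 7 1-[2,4-bis(benzyloxy)-6-hydroxy-3,5-diiodophenyl]ethanone
Conditions: N-iodosuccinimide (2.2 equiv), CF3CO2H (cat.), MeCN, 0 → 25 °C, dark
Reagents that add atoms: N-iodosuccinimide, O=C1CCC(=O)N1I
Why: Electrophilic aromatic iodination; C3 and C5 are the only free ring positions, each ortho or para to three oxygen donors including the free phenol, whereas the benzyl rings are not activated and no acid-labile group is present yet.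

Step 6
Reactants: 7 1-[2,4-bis(benzyloxy)-6-hydroxy-3,5-diiodophenyl]ethanone
Product: 8 1-[2,4-bis(benzyloxy)-3,5-diiodo-6-(methoxymethoxy)phenyl]ethanone
Conditions: NaH, DMF, 0 °C; MeOCH2Cl, 0 → 25 °C
Reagents that add atoms: chloromethyl methyl ether, COCCl
Why: Acetal protection of the chelated phenoxide as in step 2; capping it keeps the diiodide from becoming a deactivated phenoxide in the basic coupling and sets the same latent O1 as in the outer rings.

Step 7
Reactants: 8 1-[2,4-bis(benzyloxy)-3,5-diiodo-6-(methoxymethoxy)phenyl]ethanone; 4 1-[3,4-bis(benzyloxy)-2-(methoxymethoxy)-6-(4,4,5,5-tetramethyl-1,3,2-dioxaborolan-2-yl)phenyl]ethanone (2 equivalents react, 2.6 used)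
Product: 9 terphenyl tris(methyl ketone): 1-acetyl-2,4-bis(benzyloxy)-6-(methoxymethoxy)benzene carrying a 2-acetyl-4,5-bis(benzyloxy)-3-(methoxymethoxy)phenyl group at C3 and at C5
Conditions: Pd(OAc)2 (10 mol %), SPhos (2-dicyclohexylphosphino-2',6'-dimethoxybiphenyl, 20 mol %), K3PO4, toluene/H2O (10:1), 90 °C, degassed
Reagents that add atoms: none
Why: Twofold Suzuki–Miyaura coupling; the bulky electron-rich biarylphosphine supports oxidative addition of zerovalent palladium into the hindered electron-rich C–I bonds and reductive elimination to tri-ortho-substituted biaryls, and ketones, acetals and benzyl ethers tolerate aqueous phosphate.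

Step 8
Reactants: 9 terphenyl tris(methyl ketone); 10 N,N-dimethylformamide dimethyl acetal (3 equiv)
Product: 11 tris-enaminone: 9 with each acetyl group converted into an (E)-3-(dimethylamino)prop-2-enoyl group
Conditions: 10 in excess (9 equiv charged), toluene, 110 °C, MeOH distilled off
Reagents that add atoms: N,N-dimethylformamide dimethyl acetal (second and third equivalents of 10), COC(OC)N(C)C
Why: Condensation of a methyl ketone with an amide acetal, once at each of the three acetyl groups, so that three molecules of 10 each deliver one CH–NMe2 unit; the acetyl CH3 groups are the only acidic C–H bonds, methanol distils off, and the conjugated E-enaminone is the stable product.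

Step 9
Reactants: 11 tris-enaminone
Product: 13 tris-chromone 5,7-bis(benzyloxy)-6,8-bis[7,8-bis(benzyloxy)-4-oxo-4H-chromen-5-yl]-4H-chromen-4-one, via tris-phenol enaminone 12 (not isolated)
Conditions: conc. aq HCl, THF/MeOH, 50 °C
Reagents that add atoms: none
Why: Acid cleaves the three acetals, each freed phenol adds to its protonated enaminone (6-endo oxa-Michael) and dimethylamine is eliminated to give the pyranone (enaminone route to chromones); aryl benzyl ethers are stable to dilute HCl at this temperature.

Step 10
Reactants: 14 4-bromobenzene-1,2-diol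
Product: 15 1,2-bis(benzyloxy)-4-bromobenzene
Conditions: BnBr (2.2 equiv), K2CO3, DMF, 60 °C
Reagents that add atoms: benzyl bromide, BrCc1ccccc1
Why: Williamson etherification of both catechol hydroxyls; there is no competing site.

Step 11
Reactants: 15 1,2-bis(benzyloxy)-4-bromobenzene
Product: 18 [3,4-bis(benzyloxy)phenyl]boronic acid, via [3,4-bis(benzyloxy)phenyl]lithium 16 (not isolated), via lithium aryltriisopropoxyborate 17 (not isolated)
Conditions: n-BuLi, THF, −78 °C; B(O-i-Pr)3, −78 → 0 °C; 1 M aq HCl
Reagents that add atoms: triisopropyl borate, CC(C)OB(OC(C)C)OC(C)C; water, O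
Why: Bromine–lithium exchange at −78 °C is faster than benzylic deprotonation; the aryllithium is trapped by the borate and the ate complex is hydrolysed to the boronic acid.

Step 12
Reactants: 13 tris-chromone; 18 [3,4-bis(benzyloxy)phenyl]boronic acid (3 equiv)
Product: 19 tris-(2S)-flavanone: (2S)-5,7-bis(benzyloxy)-2-[3,4-bis(benzyloxy)phenyl]-6,8-bis{(2S)-7,8-bis(benzyloxy)-2-[3,4-bis(benzyloxy)phenyl]-4-oxochroman-5-yl}chroman-4-one
Conditions: Pd(OCOCF3)2 (15 mol %), (R)-4-tert-butyl-2-(pyridin-2-yl)-4,5-dihydro-1,3-oxazole (18 mol %), NH4PF6 (90 mol %), H2O (15 equiv), 18 in twofold excess (6 equiv charged), ClCH2CH2Cl, 60 °C, no added oxidant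
Reagents that add atoms: [3,4-bis(benzyloxy)phenyl]boronic acid (second and third equivalents of 18), OB(O)c1ccc(OCc2ccccc2)c(OCc2ccccc2)c1
Why: This is the enantioselective conjugate addition of an arylboronic acid to an enone under divalent palladium, and the closest known reaction type is the palladium/pyridine–oxazoline arylation of chromones to flavanones. Transmetalation from 18 gives a cationic aryl–palladium complex, the C2=C3 bond of a chromone coordinates and inserts into the palladium–aryl bond with the aryl group going to C2, and water protonates the palladium enolate, releasing the flavanone and returning divalent palladium without a redox change. No ring is closed; three C2–C1' bonds are formed, one from each of three molecules of 18. Each new stereocentre (C2 of each unit) is controlled by the ligand alone in the insertion step, where the tert-butyl group of the oxazoline shields one face of the bound enone. The (R)-ligand is chosen because the insertion model for cyclic enones has the (S)-ligand deliver aryl to the face that would be 2R in a chromone; the antipode is equally accessible if the sense proves opposite. The three enones are insulated by twisted biaryl bonds and have no stereocentre nearby, so the three additions should be independent and matched, and an occasional wrong-face addition gives a diastereomer that chromatography can remove. The step needs 1,4-addition rather than β-hydride elimination to a flavone (secured by excluding oxidants and supplying water for fast protonation) and attack at C2 only (C2 and C3 are unsubstituted and C2 is the enone β-carbon). It also needs complete reaction at all three sites, for which excess 18 is used; the excess also covers protodeboronation of this electron-rich acid.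

Step 13
Reactants: 19 tris-(2S)-flavanone
Product: 20 tris(silyl enol ether): 19 with each C4 ketone converted into a 4-(tert-butyldimethylsilyloxy)-2H-chromene (C3=C4), 2S at each C2
Conditions: t-BuMe2SiOSO2CF3 (4.5 equiv), Et3N (9 equiv), CH2Cl2, 0 °C
Reagents that add atoms: tert-butyldimethylsilyl trifluoromethanesulfonate, CC(C)(C)[Si](C)(C)OS(=O)(=O)C(F)(F)F
Why: Soft enolisation: the silyl triflate activates each carbonyl and the amine removes H3, so the enol ether forms without a free enolate that could expel O1 (retro-oxa-Michael) and racemise C2; C2 itself is not touched.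

Step 14
Reactants: 20 tris(silyl enol ether)
Product: 22 tris-(2R,3R)-3-hydroxyflavanone (19 bearing a hydroxyl at each C3 trans to the C2 aryl group), via tris(silyloxy epoxide) 21 (not isolated)
Conditions: dimethyldioxirane (3.6 equiv), acetone/CH2Cl2, −78 → 0 °C; then HF·pyridine, THF, 0 °C
Reagents that add atoms: dimethyldioxirane, CC1(C)OO1
Why: Rubottom oxidation: the dioxirane epoxidises each electron-rich enol ether on the face opposite the C2 aryl group and buffered fluoride opens the silyloxy epoxide to the α-hydroxy ketone, so C3 is set trans to the aryl group by substrate control; a cis isomer would equilibrate through the enol to the diequatorial trans isomer.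

Step 15
Reactants: 22 tris-(2R,3R)-3-hydroxyflavanone
Product: 23 tris(flavan-3,4-diol): each unit (2R,3S) with a secondary hydroxyl at C4 (C4 epimers, not separated)
Conditions: NaBH4, THF/MeOH, 0 °C
Reagents that add atoms: none
Why: Borohydride reduction of the three α-hydroxy ketones; the configuration at C4 is immaterial because the next step removes that centre, and the cold, nearly neutral medium should not epimerise C2 or C3.

Step 16
Reactants: 23 tris(flavan-3,4-diol)
Product: 24 tris-(2R,3S)-flavan-3-ol dodecabenzyl ether (25 with all twelve phenols benzylated)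
Conditions: Et3SiH (excess), CF3CO2H, CH2Cl2, −20 → 0 °C
Reagents that add atoms: none
Why: Ionic hydrogenation: acid ionises each benzylic C4 hydroxyl to a cation stabilised by the ortho and para oxygens of ring A and the silane delivers hydride; the secondary C3 hydroxyl does not ionise, so C2 and C3 keep their configuration.

Step 17
Reactants: 24 tris-(2R,3S)-flavan-3-ol dodecabenzyl ether
Product: 25 target CNP0171327.1
Conditions: H2 (1 atm), Pd(OH)2/C, THF/MeOH, 25 °C, then filtration and freeze-drying under argon
Reagents that add atoms: none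
Why: Hydrogenolysis of twelve aryl benzyl ethers under neutral conditions; the cyclic C2–O1 bond of flavans normally survives these conditions and no stereocentre is involved.

## Compound list

1 | 1-(2,3,4-trihydroxyphenyl)ethanone | CC(=O)c1ccc(O)c(O)c1O | starting material
2 | 1-[3,4-bis(benzyloxy)-2-hydroxyphenyl]ethanone | CC(=O)c1ccc(OCc2ccccc2)c(OCc2ccccc2)c1O | intermediate
3 | 1-[3,4-bis(benzyloxy)-2-(methoxymethoxy)phenyl]ethanone | CC(=O)c1ccc(OCc2ccccc2)c(OCc2ccccc2)c1OCOC | intermediate
4 | 1-[3,4-bis(benzyloxy)-2-(methoxymethoxy)-6-(4,4,5,5-tetramethyl-1,3,2-dioxaborolan-2-yl)phenyl]ethanone | CC(=O)c1c(B2OC(C)(C)C(C)(C)O2)cc(OCc2ccccc2)c(OCc2ccccc2)c1OCOC | intermediate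
5 | 1-(2,4,6-trihydroxyphenyl)ethanone | CC(=O)c1c(O)cc(O)cc1O | starting material
6 | 1-[2,4-bis(benzyloxy)-6-hydroxyphenyl]ethanone | CC(=O)c1c(O)cc(OCc2ccccc2)cc1OCc2ccccc2 | intermediate
7 | 1-[2,4-bis(benzyloxy)-6-hydroxy-3,5-diiodophenyl]ethanone | CC(=O)c1c(O)c(I)c(OCc2ccccc2)c(I)c1OCc2ccccc2 | intermediate
8 | 1-[2,4-bis(benzyloxy)-3,5-diiodo-6-(methoxymethoxy)phenyl]ethanone | CC(=O)c1c(OCOC)c(I)c(OCc2ccccc2)c(I)c1OCc2ccccc2 | intermediate
9 | terphenyl tris(methyl ketone): 1-acetyl-2,4-bis(benzyloxy)-6-(methoxymethoxy)benzene with a 2-acetyl-4,5-bis(benzyloxy)-3-(methoxymethoxy)phenyl group at C3 and at C5 | CC(=O)c1c(OCOC)c(-c2cc(OCc3ccccc3)c(OCc3ccccc3)c(OCOC)c2C(C)=O)c(OCc2ccccc2)c(-c2cc(OCc3ccccc3)c(OCc3ccccc3)c(OCOC)c2C(C)=O)c1OCc2ccccc2 | intermediate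
10 | N,N-dimethylformamide dimethyl acetal | COC(OC)N(C)C | starting material
11 | tris-enaminone: 9 with each acetyl as (E)-3-(dimethylamino)prop-2-enoyl | CN(C)/C=C/C(=O)c1c(OCOC)c(-c2cc(OCc3ccccc3)c(OCc3ccccc3)c(OCOC)c2C(=O)/C=C/N(C)C)c(OCc2ccccc2)c(-c2cc(OCc3ccccc3)c(OCc3ccccc3)c(OCOC)c2C(=O)/C=C/N(C)C)c1OCc2ccccc2 | intermediate
12 | tris-phenol enaminone: 11 with the three methoxymethyl ethers cleaved to phenols | CN(C)/C=C/C(=O)c1c(O)c(-c2cc(OCc3ccccc3)c(OCc3ccccc3)c(O)c2C(=O)/C=C/N(C)C)c(OCc2ccccc2)c(-c2cc(OCc3ccccc3)c(OCc3ccccc3)c(O)c2C(=O)/C=C/N(C)C)c1OCc2ccccc2 | intermediate (not isolated)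
13 | tris-chromone: 5,7-bis(benzyloxy)-6,8-bis[7,8-bis(benzyloxy)-4-oxo-4H-chromen-5-yl]-4H-chromen-4-one | O=c1ccoc2c(OCc9ccccc9)c(OCc9ccccc9)cc(-c3c(OCc9ccccc9)c4c(=O)ccoc4c(-c5cc(OCc9ccccc9)c(OCc9ccccc9)c6occc(=O)c56)c3OCc9ccccc9)c12 | intermediate
14 | 4-bromobenzene-1,2-diol | Oc1ccc(Br)cc1O | starting material
15 | 1,2-bis(benzyloxy)-4-bromobenzene | Brc1ccc(OCc2ccccc2)c(OCc2ccccc2)c1 | intermediate
16 | [3,4-bis(benzyloxy)phenyl]lithium | [Li]c1ccc(OCc2ccccc2)c(OCc2ccccc2)c1 | intermediate (not isolated)
17 | lithium [3,4-bis(benzyloxy)phenyl]tri(propan-2-yloxy)borate | [Li+].CC(C)O[B-](OC(C)C)(OC(C)C)c1ccc(OCc2ccccc2)c(OCc2ccccc2)c1 | intermediate (not isolated)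
18 | [3,4-bis(benzyloxy)phenyl]boronic acid | OB(O)c1ccc(OCc2ccccc2)c(OCc2ccccc2)c1 | intermediate
19 | tris-(2S)-flavanone, all twelve phenols benzylated | c9ccccc9COc1ccc([C@H]2Oc3c(OCc9ccccc9)c(OCc9ccccc9)cc(-c4c(OCc9ccccc9)c5c(c(-c6cc(OCc9ccccc9)c(OCc9ccccc9)c7c6C(=O)C[C@@H](c6ccc(OCc9ccccc9)c(OCc9ccccc9)c6)O7)c4OCc9ccccc9)O[C@H](c4ccc(OCc9ccccc9)c(OCc9ccccc9)c4)CC5=O)c3C(=O)C2)cc1OCc9ccccc9 | intermediate
20 | tris(tert-butyldimethylsilyl enol ether) of 19 (three 4-silyloxy-2H-chromenes, 2S at each C2) | c9ccccc9COc1ccc([C@H]2Oc3c(OCc9ccccc9)c(OCc9ccccc9)cc(-c4c(OCc9ccccc9)c5c(c(-c6cc(OCc9ccccc9)c(OCc9ccccc9)c7c6C(O[Si](C)(C)C(C)(C)C)=C[C@@H](c6ccc(OCc9ccccc9)c(OCc9ccccc9)c6)O7)c4OCc9ccccc9)O[C@H](c4ccc(OCc9ccccc9)c(OCc9ccccc9)c4)C=C5O[Si](C)(C)C(C)(C)C)c3C(O[Si](C)(C)C(C)(C)C)=C2)cc1OCc9ccccc9 | intermediate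
21 | tris(3,4-epoxy-4-silyloxyflavan): 20 with an oxirane across each C3–C4 on the face opposite the C2 aryl group | c9ccccc9COc1ccc([C@H]2Oc3c(OCc9ccccc9)c(OCc9ccccc9)cc(-c4c(OCc9ccccc9)c5c(c(-c6cc(OCc9ccccc9)c(OCc9ccccc9)c7c6[C@]8(O[Si](C)(C)C(C)(C)C)O[C@@H]8[C@@H](c6ccc(OCc9ccccc9)c(OCc9ccccc9)c6)O7)c4OCc9ccccc9)O[C@H](c4ccc(OCc9ccccc9)c(OCc9ccccc9)c4)[C@H]8O[C@]85O[Si](C)(C)C(C)(C)C)c3[C@]8(O[Si](C)(C)C(C)(C)C)O[C@H]28)cc1OCc9ccccc9 | intermediate (not isolated)
22 | tris-(2R,3R)-3-hydroxyflavanone (3-hydroxyl trans to the C2 aryl in each unit) | c9ccccc9COc1ccc([C@H]2Oc3c(OCc9ccccc9)c(OCc9ccccc9)cc(-c4c(OCc9ccccc9)c5c(c(-c6cc(OCc9ccccc9)c(OCc9ccccc9)c7c6C(=O)[C@H](O)[C@@H](c6ccc(OCc9ccccc9)c(OCc9ccccc9)c6)O7)c4OCc9ccccc9)O[C@H](c4ccc(OCc9ccccc9)c(OCc9ccccc9)c4)[C@@H](O)C5=O)c3C(=O)[C@@H]2O)cc1OCc9ccccc9 | intermediate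
23 | tris(flavan-3,4-diol), (2R,3S) in each unit, C4 epimers | c9ccccc9COc1ccc([C@H]2Oc3c(OCc9ccccc9)c(OCc9ccccc9)cc(-c4c(OCc9ccccc9)c5c(c(-c6cc(OCc9ccccc9)c(OCc9ccccc9)c7c6C(O)[C@H](O)[C@@H](c6ccc(OCc9ccccc9)c(OCc9ccccc9)c6)O7)c4OCc9ccccc9)O[C@H](c4ccc(OCc9ccccc9)c(OCc9ccccc9)c4)[C@@H](O)C5O)c3C(O)[C@@H]2O)cc1OCc9ccccc9 | intermediate
24 | tris-(2R,3S)-flavan-3-ol dodecabenzyl ether | c9ccccc9COc1ccc([C@H]2Oc3c(OCc9ccccc9)c(OCc9ccccc9)cc(-c4c(OCc9ccccc9)c5c(c(-c6cc(OCc9ccccc9)c(OCc9ccccc9)c7c6C[C@H](O)[C@@H](c6ccc(OCc9ccccc9)c(OCc9ccccc9)c6)O7)c4OCc9ccccc9)O[C@H](c4ccc(OCc9ccccc9)c(OCc9ccccc9)c4)[C@@H](O)C5)c3C[C@@H]2O)cc1OCc9ccccc9 | intermediate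
25 | CNP0171327.1: central (2R,3S)-3',4',5,7-tetrahydroxyflavan-3-ol bonded at C6 and C8 to C5 of two (2R,3S)-3',4',7,8-tetrahydroxyflavan-3-ol units | Oc1ccc([C@H]2Oc3c(O)c(O)cc(-c4c(O)c5c(c(-c6cc(O)c(O)c7c6C[C@H](O)[C@@H](c6ccc(O)c(O)c6)O7)c4O)O[C@H](c4ccc(O)c(O)c4)[C@@H](O)C5)c3C[C@@H]2O)cc1O | target

## Step count and risks

Total: 17 steps. Longest linear sequence: 12 steps (1 → 2 → 3 → 4 → 9 → 11 → 13 → 19 → 20 → 22 → 23 → 24 → 25; the branch from 5 through 6, 7 and 8 is equally long; the branch from 14 is 8 steps).

Least certain steps:

Step 12 (key step). The most likely failure is incomplete reaction at the central chromone. That unit is the least electrophilic (two alkoxy donors conjugated to its carbonyl) and its C2 lies next to the C8 aryl group, so the catalyst may bind poorly or with lower facial discrimination there. Protodeboronation and homocoupling of the electron-rich boronic acid compete for the catalyst. β-Hydride elimination from the palladium enolate would dehydrogenate a unit to a flavone and lose its stereocentre. Fallback: from 13, carry out the threefold addition of 18 with monovalent rhodium ([Rh(OH)(cod)]2 with a chiral diene or an electron-poor atropisomeric bisphosphine, toluene/H2O, 40–60 °C). This is a different metal and mechanism (neutral aryl–rhodium species, hydrolysis of an oxa-π-allyl rhodium enolate) with its own precedent on chromones, and it returns to the route at 19 without any new compound.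

Step 3. The catalyst may borylate C–H bonds of the benzyl rings without direction, or the enolisable methyl ketone may be O-borylated and stall turnover; either would give mixtures or low conversion. Fallback: from 3, condensation with 1,1-dimethylhydrazine gives the N,N-dimethylhydrazone F1. Its nitrogen donor directs iridium-catalysed ortho-borylation ([Ir(OMe)(cod)]2, a hemilabile pyridine–hydrazone ligand, B2pin2, THF, 55 °C) much more strongly than a ketone does, to give the borylated hydrazone F2. F2 is coupled with 8 under the conditions of step 7 to the terphenyl bis-hydrazone F3, and mild hydrolysis (CuCl2, THF/aqueous buffer) returns the ketones, rejoining the route at 9.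

Step 7. Protodeboronation of the ortho-acyl boronate may outrun the second, more hindered coupling, and the electron-rich diiodide may undergo hydrodeiodination, so that the reaction stops after one biaryl bond. Fallback: move the coupling to the chromone oxidation level, where the electrophile is less electron-rich and flatter. From 8, condensation with 10 gives the diiodo enaminone F4, and acid gives 5,7-bis(benzyloxy)-6,8-diiodochromone F5. Suzuki–Miyaura coupling of F5 with 4 gives the chromone bis(methyl ketone) F6, condensation with 10 gives the bis-enaminone F7, and acid then closes the two outer pyranones, rejoining the route at 13.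

Step 13 (and the oxidation in step 14 that depends on it). Ring C may open by retro-oxa-Michael elimination during enolisation, which would scramble C2; the peri-alkoxy ketone of the central unit may silylate incompletely; and epoxidation may be less face-selective on one unit. Fallback: from 19, NaBH4 reduction gives the tris(flavan-4-ol) F8, and mild acid-catalysed dehydration (pyridinium p-toluenesulfonate, toluene, 80 °C) gives the tris-(2S)-flav-3-ene F9 (the same structure as A7). Hydroboration with BH3·THF anti to the C2 aryl group, then NaOH/H2O2, places the hydroxyl at C3 trans to the aryl group and rejoins the route at 24. This path is one step shorter, but its regiochemistry and stereochemistry at C3 lack the thermodynamic safeguard of the ketone route, which is why it is the reserve.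

Step 16. The C4 cations may react in other ways before hydride arrives: a 1,2-hydride shift from C3 would give a C3 ketone, capture by an electron-rich ring would give oligomers, and the acid may start to remove benzyl groups. Fallback: from 23, hydrogenolyse directly over Pd(OH)2/C (H2, THF/MeOH, a little AcOH). This cleaves the three benzylic C4–O bonds together with the twelve benzyl ethers on the metal surface, without free cations in solution, and returns to the route at 25 without any new compound.

## Further compounds

F1 | step 3 | N,N-dimethylhydrazone of 3 | CC(=NN(C)C)c1ccc(OCc2ccccc2)c(OCc2ccccc2)c1OCOC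
F2 | step 3 | N,N-dimethylhydrazone of 4 (6-pinacolboryl derivative of F1) | CC(=NN(C)C)c1c(B2OC(C)(C)C(C)(C)O2)cc(OCc2ccccc2)c(OCc2ccccc2)c1OCOC
F3 | step 3 | 9 with both outer acetyl groups as N,N-dimethylhydrazones | CC(=O)c1c(OCOC)c(-c2cc(OCc3ccccc3)c(OCc3ccccc3)c(OCOC)c2C(C)=NN(C)C)c(OCc2ccccc2)c(-c2cc(OCc3ccccc3)c(OCc3ccccc3)c(OCOC)c2C(C)=NN(C)C)c1OCc2ccccc2
F4 | step 7 | (E)-1-[2,4-bis(benzyloxy)-3,5-diiodo-6-(methoxymethoxy)phenyl]-3-(dimethylamino)prop-2-en-1-one | CN(C)/C=C/C(=O)c1c(OCOC)c(I)c(OCc2ccccc2)c(I)c1OCc2ccccc2
F5 | step 7 | 5,7-bis(benzyloxy)-6,8-diiodo-4H-chromen-4-one | O=c1ccoc2c(I)c(OCc3ccccc3)c(I)c(OCc3ccccc3)c12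
F6 | step 7 | 5,7-bis(benzyloxy)-6,8-bis[2-acetyl-4,5-bis(benzyloxy)-3-(methoxymethoxy)phenyl]-4H-chromen-4-one | O=c1ccoc2c(-c3cc(OCc4ccccc4)c(OCc4ccccc4)c(OCOC)c3C(C)=O)c(OCc3ccccc3)c(-c3cc(OCc4ccccc4)c(OCc4ccccc4)c(OCOC)c3C(C)=O)c(OCc3ccccc3)c12
F7 | step 7 | F6 with both acetyl groups as (E)-3-(dimethylamino)prop-2-enoyl | O=c1ccoc2c(-c3cc(OCc4ccccc4)c(OCc4ccccc4)c(OCOC)c3C(=O)/C=C/N(C)C)c(OCc3ccccc3)c(-c3cc(OCc4ccccc4)c(OCc4ccccc4)c(OCOC)c3C(=O)/C=C/N(C)C)c(OCc3ccccc3)c12
F8 | step 13 | tris(flavan-4-ol) from 19, 2S at each C2, C4 epimers | c9ccccc9COc1ccc([C@H]2Oc3c(OCc9ccccc9)c(OCc9ccccc9)cc(-c4c(OCc9ccccc9)c5c(c(-c6cc(OCc9ccccc9)c(OCc9ccccc9)c7c6C(O)C[C@@H](c6ccc(OCc9ccccc9)c(OCc9ccccc9)c6)O7)c4OCc9ccccc9)O[C@H](c4ccc(OCc9ccccc9)c(OCc9ccccc9)c4)CC5O)c3C(O)C2)cc1OCc9ccccc9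
F9 | step 13 | tris-(2S)-flav-3-ene, phenols benzylated | c9ccccc9COc1ccc([C@H]2Oc3c(OCc9ccccc9)c(OCc9ccccc9)cc(-c4c(OCc9ccccc9)c5c(c(-c6cc(OCc9ccccc9)c(OCc9ccccc9)c7c6C=C[C@@H](c6ccc(OCc9ccccc9)c(OCc9ccccc9)c6)O7)c4OCc9ccccc9)O[C@H](c4ccc(OCc9ccccc9)c(OCc9ccccc9)c4)C=C5)c3C=C2)cc1OCc9ccccc9
F0 | step 12 | none | none
F0 | step 16 | none | none
A1 | alternative 1 | 6,8-diarylflavan ether with both outer rings A formed (C7 hydroxyl free, C8 and C8a tert-butyl ethers, side-chain diols as acetonides) | c9ccccc9COc1c(-c2cc(O)c(OC(C)(C)C)c(OC(C)(C)C)c2C[C@@H]2OC(C)(C)O[C@H]2c2ccc(OCc9ccccc9)c(OCc9ccccc9)c2)c(OCc9ccccc9)c(-c2cc(O)c(OC(C)(C)C)c(OC(C)(C)C)c2C[C@@H]2OC(C)(C)O[C@H]2c2ccc(OCc9ccccc9)c(OCc9ccccc9)c2)c2O[C@H](c3ccc(OCc9ccccc9)c(OCc9ccccc9)c3)[C@@H](OCc9ccccc9)Cc12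
A2 | alternative 1 | bis(cyclobutenone): central benzylated flavan carrying a 2-substituted 4-oxocyclobut-1-enyl group at C6 and at C8 | c9ccccc9COc1c(C2=C(C[C@@H]3OC(C)(C)O[C@H]3c3ccc(OCc9ccccc9)c(OCc9ccccc9)c3)C(=O)C2)c(OCc9ccccc9)c(C2=C(C[C@@H]3OC(C)(C)O[C@H]3c3ccc(OCc9ccccc9)c(OCc9ccccc9)c3)C(=O)C2)c2O[C@H](c3ccc(OCc9ccccc9)c(OCc9ccccc9)c3)[C@@H](OCc9ccccc9)Cc12
A3 | alternative 1 | di-tert-butoxyethyne | CC(C)(C)OC#COC(C)(C)C
A4 | alternative 2 | tris-(2S,3S)-trans-epoxide | c9ccccc9COc1ccc([C@@H]8O[C@H]8Cc2c(OCOC)c(OCc9ccccc9)c(OCc9ccccc9)cc2-c2c(OCc9ccccc9)c(C[C@@H]8O[C@H]8c3ccc(OCc9ccccc9)c(OCc9ccccc9)c3)c(OCOC)c(-c3cc(OCc9ccccc9)c(OCc9ccccc9)c(OCOC)c3C[C@@H]8O[C@H]8c3ccc(OCc9ccccc9)c(OCc9ccccc9)c3)c2OCc9ccccc9)cc1OCc9ccccc9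
A5 | alternative 2 | terphenyl tris(arylacetaldehyde) | O=CCc1c(OCOC)c(OCc9ccccc9)c(OCc9ccccc9)cc1-c1c(OCc9ccccc9)c(CC=O)c(OCOC)c(-c2cc(OCc9ccccc9)c(OCc9ccccc9)c(OCOC)c2CC=O)c1OCc9ccccc9
A6 | alternative 2 | (2R,5R)-1-[3,4-bis(benzyloxy)benzyl]-2,5-dimethylthiolanium bromide (one antipode of a C2-symmetric sulfonium salt) | C[C@@H]1CC[C@@H](C)[S+]1Cc1ccc(OCc2ccccc2)c(OCc2ccccc2)c1.[Br-]
A7 | alternative 3 | tris-(2S)-flav-3-ene, phenols benzylated | c9ccccc9COc1ccc([C@H]2Oc3c(OCc9ccccc9)c(OCc9ccccc9)cc(-c4c(OCc9ccccc9)c5c(c(-c6cc(OCc9ccccc9)c(OCc9ccccc9)c7c6C=C[C@@H](c6ccc(OCc9ccccc9)c(OCc9ccccc9)c6)O7)c4OCc9ccccc9)O[C@H](c4ccc(OCc9ccccc9)c(OCc9ccccc9)c4)C=C5)c3C=C2)cc1OCc9ccccc9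
A8 | alternative 3 | tris-diene: terphenyl with a vinyl group on each C4a and an (S)-1-arylallyl ether on each O1 | c9ccccc9COc1ccc([C@H](C=C)Oc3c(OCc9ccccc9)c(OCc9ccccc9)cc(-c4c(OCc9ccccc9)c(C=C)c(c(-c6cc(OCc9ccccc9)c(OCc9ccccc9)c(O[C@H](c7ccc(OCc9ccccc9)c(OCc9ccccc9)c7)C=C)c6C=C)c4OCc9ccccc9)O[C@H](c4ccc(OCc9ccccc9)c(OCc9ccccc9)c4)C=C)c3C=C)cc1OCc9ccccc9
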